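Fold the two exits of G into one number before reckoning anything else.

    J + G.D → J.G.D (k1 = 4.9 L mol⁻¹ h⁻¹)
    G + D → G.D (k2 = 1.0 L mol⁻¹ h⁻¹)
    X + J.G.D → Z (k3 = 5.5 L mol⁻¹ h⁻¹)
    2 G → G2 (k4 = 2.9 L mol⁻¹ h⁻¹)

the same everywhere: G 0.016 M; D 0.0160 M
- west: J 8.00 mM (fed, over 16.0 d); X 0.0400 M; time 20 d; all but J at the start; J goes in evenly over 16.0 d, the run ends at 20 d
- north-east: J 8.00 mM; X 0.0400 M (fed, over 16.0 d); time 20 d; a stirred flask in which X is dosed at a steady rate over 16.0 d without added volume, worked up at 20 d
- south-west: J 8.00 mM; X 0.0400 M; one stirred flow tank at steady state, fed with the mixture as stated, mean residence time 20 d
- south-east: J 8.00 mM; X 0.0400 M; time 20 d; a closed flask charged with all of it at once and left for 20 d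

- percentages count the G that a species holds: one G2 counts as two
- where a step has two of a species, its rate is k times that concentration squared, and two are used at each turn
- the stated concentrations are those of everything mixed, before any reaction; amounts are the same in each set-up
- the feed brings no volume worth counting
- run time (west): 20 d

1. the set-up with the highest amount of Z at the outlet or at the end, in percent of the G put in ("none" if the first two lie within 2 percentage points) (west / north-east / south-west / south-east / none)
2. amount of Z at the outlet or at the end, in percent of the G put in, west
3. amount of Z at the outlet or at the end, in percent of the G put in, north-east
4. amount of Z at the outlet or at the end, in percent of the G put in, south-west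
5. amount of Z at the outlet or at the end, in percent of the G put in, south-east

Dimerisation goes with c_G squared and capture by D with c_G once, so c_G sets the order of the loss and the split moves as G falls. At the charge, 5.80 G go to G2 for each G taken by D. This ratio, twice the dimerisation constant times c_G over the capture constant times c_D, is our partition number N, a selectivity factor. J and X act downstream of G.D, so west, north-east and south-east share one N. Integrating the split down to zero G, with c_D held, gives a captured share of ln(one plus N) over N, which is 33.1 %.

Is one number enough? The J charge covers 50.0 % of G, more than that share. With the other concentrations as charged in south-east, G.D has a half-life of 0.74 d by its reaction with J and J.G.D one of 0.13 d by its reaction with X, each far shorter than the 20 d run, so what is captured in south-east should reach Z. But capture of that share leaves c_D at 66.9 % of its charge, and the same formula with N at that c_D gives 26.2 %. We commit to Z between these two ends in west, north-east and south-east.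

Setting the feed of G equal to dimerisation, with capture and outflow left aside, gives a rough outlet c_G for south-west of 0.00240 M. South-west reacts at its outlet level of G, so N there is 0.869, and one over one plus N gives 53.5 %, more than the batch share, though roughly, since c_D is held.

The forecast gave 28 % for west, 28 % for north-east, 28.2 % for south-east and 36.2 % for south-west, best south-west: “The stirred tank holds G low while D stays comparatively high”.

The flasks give 30.1 % in west, 30.5 % in north-east, 30.5 % in south-east and 36.2 % in south-west, so south-west is best, and its figure is less than our rough 53.5 %. Take west with 0.040 M of G and the other charges unchanged. There N is 14.5, the share with c_D held is 18.9 %, and with c_D drawn down it is 12.2 %. That flask ends with 59 % of its D left and Z at 15.6 %.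

The constants used here come from no measurement; the run is a simulation.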